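**Retrosynthetic overview**
1. Labels: the decalin uses drimane numbering (C4 = C(CH3)(C19O2H), C5 and C10 = ring fusion, C7=C8(CH3), C9–C11H2). The carbocycle is C1' (oxirane C on C11), C2' (oxirane CH), C3' (CHOH), C4' (=C–CH2OH), C5' (=CH), C6' (CHOH).
2. Feature: ring C1'–C6' carries oxygen on the para pair C3'/C6' and carbon on the para pair C1'/C4', so it is a dearomatised 2,5-dialkylhydroquinone. The oxirane and both carbinols go back to quinone monoketal 22 (C3' ketal, C6' ketone), and 22 goes back to 4-methoxyphenol 21.
3. Key disconnection: 21 is cut at C2'–C3', C1'–C6' and C5'–C6'. The pieces are the terminal alkyne C11–C1'≡C2'H (13), the chromium-bound alkenylcarbene C3'(OMe)–C4'(CH2OSi)=C5'H2 (19) and one CO ligand (C6').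
4. The decalin is not built. Both rings and C4, C5, C9, C10 come from andrographolide (C3 deoxygenated, C19 oxidised, both alkenes ozonised, C12 aldehyde to alkyne, C8 ketone to enol triflate to C7=C8–CH3).
5. Order of rings: the two decalin rings (chiral pool), then carbocycle C1'–C6' (step 11), then the oxirane (step 13).

Key step: step 11

Assumption: the cinchonidine-derived ammonium salt in step 13 is taken as the catalyst that brings the peroxide to the C1'=C2' face drawn for 23; if a pilot run shows the other face, the pseudoenantiomeric cinchonine-derived salt replaces it with no other change.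

**Step 1**
Reactants: 1 andrographolide
Product: 2 andrographolide 3,19-O-thiocarbonate
Conditions: 1,1'-thiocarbonyldiimidazole (1.1 equiv, slow addition), THF, rt → 40 °C
Reagents that add atoms: 1,1'-thiocarbonyldiimidazole, S=C(n1ccnc1)n1ccnc1
Why: Thiocarbonyl transfer from an azolide, in which the primary C19–OH is acylated first and the equatorial C3–OH then closes the six-membered cyclic thionocarbonate faster than a second reagent molecule reaches the lone allylic C14–OH, the same 1,3-diol selectivity that 1 shows in acetonide formation.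

**Step 2**
Reactants: 2 andrographolide 3,19-O-thiocarbonate
Product: 4 3-deoxyandrographolide, via S-stannyl thiocarbonate 3 (not isolated)
Conditions: Bu3SnH (1.5 equiv, slow addition), AIBN (cat.), PhMe, 110 °C; then KF aq; then 1 M HCl wash
Reagents that add atoms: none
Why: Barton–McCombie deoxygenation of a cyclic thionocarbonate, in which the stannyl radical adds to C=S and the adduct fragments to the secondary C3 radical rather than the primary neopentyl C19 radical, so C3 is reduced while C19 keeps its oxygen as 3, which fluoride and acid convert into the alcohol with loss of COS; the trisubstituted electron-poor C12=C13 alkene is only a slow radical acceptor.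

**Step 3**
Reactants: 4 3-deoxyandrographolide
Product: 6 19-hydroxy-8-oxo-13,14,15,16,17-pentanor-ent-labdan-12-al, via bis-ozonide 5 (not isolated)
Conditions: O3, CH2Cl2, −78 °C; Me2S, −78 °C → rt
Reagents that add atoms: ozone, [O-][O+]=O
Why: Exhaustive ozonolysis with reductive work-up needs no discrimination between the two alkenes, since C8=C17 gives the C8 ketone and C12=C13 gives the C12 aldehyde while removing the lactone together with C14, and C9 keeps its equatorial, thermodynamically preferred side chain next to the new ketone.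

**Step 4**
Reactants: 6 keto aldehyde; 7 dimethyl (1-diazo-2-oxopropyl)phosphonate
Product: 8 propargyl keto alcohol (C8=O, C9–CH2–C≡CH, C19H2OH)
Conditions: 7 (1.4 equiv), K2CO3 (2 equiv), MeOH, 0 °C → rt
Reagents that add atoms: dimethyl (1-diazo-2-oxopropyl)phosphonate, COP(=O)(OC)C(=[N+]=[N-])C(C)=O
Why: Ohira–Bestmann homologation, in which the diazomethylphosphonate anion released by methanolysis attacks only the aldehyde and leaves the hindered C8 ketone, while an aldol closure from C7 to C12 would need a 1,3-diaxial bridge across the trans-decalin and is therefore not competitive.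

**Step 5**
Reactants: 8 propargyl keto alcohol
Product: 9 propargyl keto acid (C19O2H)
Conditions: CrO3, H2SO4 aq, acetone, 0 °C
Reagents that add atoms: water, O; chromium trioxide, O=[Cr](=O)=O
Why: Jones oxidation takes the neopentyl C19 carbinol through the aldehyde hydrate to the acid, the ketone and the terminal alkyne are inert to acidic hexavalent chromium, and the quaternary C4 cannot epimerise.

**Step 6**
Reactants: 9 propargyl keto acid
Product: 10 2-(trimethylsilyl)ethyl ester of 9
Conditions: Me3SiCH2CH2OH, PPh3, DIAD, THF, 0 °C → rt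
Reagents that add atoms: 2-(trimethylsilyl)ethanol, OCC[Si](C)(C)C
Why: Mitsunobu esterification forms the C–O bond at the primary carbon of the silylethanol with the carboxylate as nucleophile, so the crowding of the axial tertiary carboxyl group does not matter, and the ester can later be cleaved at silicon rather than at the shielded carbonyl.

**Step 7**
Reactants: 10 keto ester
Product: 12 C7=C8 enol triflate, via potassium enolate 11 (not isolated)
Conditions: KN(SiMe3)2 (1.15 equiv), THF, −78 °C; Comins' reagent, −78 → −30 °C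
Reagents that add atoms: N-(5-chloropyridin-2-yl)bis(trifluoromethanesulfonimide), FC(F)(F)S(=O)(=O)N(c1ccc(Cl)cn1)S(=O)(=O)C(F)(F)F
Why: Kinetic enolisation followed by O-triflation, in which the base removes a C7 methylene proton rather than the tertiary C9–H wedged between the quaternary C10 and the propargyl arm, and one equivalent suffices because the ketone is several pK units more acidic than an alkyl acetylene.

**Step 8**
Reactants: 12 enol triflate
Product: 13 propargyl decalin ester (C7=C8–CH3, C9–C11H2–C1'≡C2'H)
Conditions: MeLi, CuI, Et2O, 0 °C; then 12 (0.25 equiv relative to cuprate), THF, −20 → 0 °C; NH4Cl aq under N2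
Reagents that add atoms: methyllithium, [Li]C (used as lithium dimethylcuprate, [Li+].C[Cu-]C)
Why: Cuprate cross-coupling of an enol triflate puts the methyl group on C8 with the double bond fixed at C7=C8, and excess reagent covers deprotonation of the alkyne, whose alkynyl ligand on copper is not transferred and is reprotonated on work-up.

**Step 9**
Reactants: 14 2-bromoprop-2-en-1-ol
Product: 15 (2-bromoallyloxy)(tert-butyl)dimethylsilane
Conditions: TBSCl, imidazole, CH2Cl2, rt
Reagents that add atoms: tert-butyldimethylsilyl chloride, CC(C)(C)[Si](C)(C)Cl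
Why: Standard imidazole-promoted silylation of a primary allylic alcohol.

**Step 10**
Reactants: 15 bromoallyl silyl ether; 16 chromium hexacarbonyl
Product: 19 pentacarbonyl{methoxy[3-(tert-butyldimethylsilyloxy)prop-1-en-2-yl]carbene}chromium, via 2-lithioallyl silyl ether 17 (not isolated), via lithium acylchromate 18 (not isolated)
Conditions: t-BuLi (2.0 equiv), Et2O, −78 °C; Cr(CO)6, THF, −78 → 0 °C; MeOTf, CH2Cl2, 0 °C → rt
Reagents that add atoms: chromium hexacarbonyl, O=C=[Cr](=C=O)(=C=O)(=C=O)(=C=O)=C=O; methyl trifluoromethanesulfonate, COS(=O)(=O)C(F)(F)F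
Why: Fischer carbene synthesis by bromine–lithium exchange, addition of the vinyllithium to a CO ligand and O-methylation of the acylmetalate, with the lithium stage kept cold so that trapping outruns the oxygen-to-carbon silyl shift; the α-substituted vinyl group gives a complex of the stable isopropenyl type.

**Step 11**
Reactants: 13 propargyl decalin ester; 19 alkenyl(methoxy)carbene complex
Product: 21 2-(decalinylmethyl)-4-methoxy-5-(silyloxymethyl)phenol, via tricarbonylchromium arene complex 20 (not isolated)
Conditions: 19 (1.5 equiv), degassed THF (0.05 M), 50 °C, Ar; then air, Et2O, rt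
Reagents that add atoms: none
Why: Thermal loss of one CO ligand from 19 frees a site for alkyne 13, which inserts into Cr=C3' to form C2'–C3' and a vinylcarbene, and migration of a CO ligand onto the new carbene carbon forms C1'–C6' and gives a chromium-bound dienylketene. Ring C1'–C6' is closed by six-electron electrocyclisation of this dienylketene (bond C5'–C6'), and tautomerisation of the cyclohexadienone gives the 4-methoxyphenol as its Cr(CO)3 complex 20, from which air removes the metal. This is the Dötz benzannulation of an alkenyl(alkoxy)carbene chromium complex with a terminal alkyne, the substrate pairing in which phenol formation is least disturbed by five-ring products. No stereocentre is formed, and C4, C5, C9 and C10 are spectators. The step needs regiocontrol only, and it is secured because the alkyne carbon carrying the neopentyl-like decalinylmethyl group stays away from the carbene substituents during insertion and so ends next to the CO-derived C6', while C2'H bonds to C3'. The two ring oxygens emerge differentiated (C3'–OMe, C6'–OH), and the hindered C7=C8 alkene, the ester and the silyl ether are inert to the carbene at this temperature.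

**Step 12**
Reactants: 21 phenol
Product: 22 quinone monoketal (C6'=O, C3'(OMe)2, C1'=C2' and C4'=C5')
Conditions: PhI(OAc)2 (1.1 equiv), MeOH, 0 °C
Reagents that add atoms: methanol, CO
Why: Oxidative dearomatisation of a 4-methoxyphenol by trivalent iodine, in which methanol is captured at the methoxy-bearing para carbon so that only C3' is ketalised and C6' becomes the single ketone.

**Step 13**
Reactants: 22 quinone monoketal
Product: 23 C1',C2'-epoxy ketone (oxirane placed as in 27)
Conditions: t-BuOOH (decane), N-benzylcinchonidinium chloride (0.2 equiv), 1 M NaOH aq, PhMe, 0 °C → rt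
Reagents that add atoms: tert-butyl hydroperoxide, CC(C)(C)OO
Why: Asymmetric phase-transfer Weitz–Scheffer epoxidation, in which the peroxide anion adds to the unsubstituted β-carbon C2' rather than the fully substituted C4', the enolate closes onto oxygen to set C1' and C2' together as a cis-fused oxirane, and the face is chosen by the chiral ammonium ion pair because the decalin centre C9 is too remote to bias it.

**Step 14**
Reactants: 23 epoxy ketone
Product: 24 C6' alcohol (OH cis to the oxirane oxygen)
Conditions: NaBH4, CeCl3·7H2O, MeOH, −78 → −40 °C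
Reagents that add atoms: none
Why: Luche 1,2-reduction, in which hydride approaches C6' anti to the oxirane oxygen, which projects steeply from one ring face and repels the borohydride, while C11 lies close to the mean ring plane, so the new hydroxyl ends cis to the oxirane.

**Step 15**
Reactants: 24 epoxy alcohol ketal
Product: 25 C3' enone (C3'=O, C4'=C5', C6'–OH)
Conditions: PPTS (0.2 equiv), acetone/H2O 10:1, rt
Reagents that add atoms: water, O
Why: Mild acid hydrolysis of an allylic dimethyl ketal through an alkene-stabilised oxocarbenium ion, under conditions that leave the oxirane, the primary silyl ether and the silylethyl ester untouched.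

**Step 16**
Reactants: 25 epoxy enone
Product: 26 C3',C6'-diol (both OH cis to the oxirane oxygen)
Conditions: NaBH4, CeCl3·7H2O, MeOH, −78 °C
Reagents that add atoms: none
Why: A second Luche 1,2-reduction, in which hydride again enters anti to the oxirane oxygen at a carbonyl flanked only by the oxirane CH, so the C3' hydroxyl is set cis to the oxirane and conjugate reduction is suppressed by the cerium salt.

**Step 17**
Reactants: 26 protected diol
Product: 27 target acid CNP0458871.1
Conditions: Bu4NF (5 equiv), THF, 0 °C → rt; then 0.5 M HCl to pH 4, 0 °C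
Reagents that add atoms: none
Why: Fluoride cleaves the silyl ether and triggers β-elimination of the silylethyl ester at silicon in one operation, and Payne migration is excluded because both alkoxides sit on the same face as the oxirane oxygen and cannot reach its carbons from the rear.

**Compound list**
1 | andrographolide | C[C@@]12CC[C@H]([C@@]([C@H]1CCC(=C)[C@H]2C/C=C/3\[C@@H](COC3=O)O)(C)CO)O | starting material
2 | andrographolide 3,19-O-thiocarbonate (six-membered cyclic thionocarbonate, 14-OH free) | C[C@@]12CC[C@H]3OC(=S)OC[C@@]3(C)[C@H]1CCC(=C)[C@H]2C/C=C/3\[C@@H](COC3=O)O | intermediate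
3 | 19-O-[(tributylstannylthio)carbonyl]-3-deoxyandrographolide (formed in the flask) | C[C@@]12CCC[C@@]([C@H]1CCC(=C)[C@H]2C/C=C/3\[C@@H](COC3=O)O)(C)COC(=O)S[Sn](CCCC)(CCCC)CCCC | intermediate
4 | 3-deoxyandrographolide (14,19-diol) | C[C@@]12CCC[C@@]([C@H]1CCC(=C)[C@H]2C/C=C/3\[C@@H](COC3=O)O)(C)CO | intermediate
5 | bis-ozonide of 4 (1,2,4-trioxolanes at C8/C17 and C12/C13, new centres undefined; formed in the flask) | C[C@@]12CCC[C@@]([C@H]1CCC3(OCOO3)[C@H]2CC4OOC5(O4)[C@H](O)COC5=O)(C)CO | intermediate
6 | 19-hydroxy-8-oxo-13,14,15,16,17-pentanor-ent-labdan-12-al | C[C@@]12CCC[C@@]([C@H]1CCC(=O)[C@H]2CC=O)(C)CO | intermediate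
7 | dimethyl (1-diazo-2-oxopropyl)phosphonate | COP(=O)(OC)C(=[N+]=[N-])C(C)=O | starting material
8 | propargyl keto alcohol (decalin centres as in 1) | C[C@@]12CCC[C@@]([C@H]1CCC(=O)[C@H]2CC#C)(C)CO | intermediate
9 | propargyl keto acid | C[C@@]12CCC[C@@]([C@H]1CCC(=O)[C@H]2CC#C)(C)C(=O)O | intermediate
10 | propargyl keto 2-(trimethylsilyl)ethyl ester | C[C@@]12CCC[C@@]([C@H]1CCC(=O)[C@H]2CC#C)(C)C(=O)OCC[Si](C)(C)C | intermediate
11 | potassium C7=C8 enolate of 10 (formed in the flask) | [K+].C[C@@]12CCC[C@@]([C@H]1CC=C([O-])[C@H]2CC#C)(C)C(=O)OCC[Si](C)(C)C | intermediate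
12 | C7=C8 enol triflate | C[C@@]12CCC[C@@]([C@H]1CC=C(OS(=O)(=O)C(F)(F)F)[C@H]2CC#C)(C)C(=O)OCC[Si](C)(C)C | intermediate
13 | propargyl decalin ester (C7=C8–CH3, C11–C1'≡C2'H) | CC1=CC[C@H]2[C@@](C)(CCC[C@@]2(C)C(=O)OCC[Si](C)(C)C)[C@@H]1CC#C | intermediate
14 | 2-bromoprop-2-en-1-ol | OCC(Br)=C | starting material
15 | (2-bromoallyloxy)(tert-butyl)dimethylsilane | C=C(Br)CO[Si](C)(C)C(C)(C)C | intermediate
16 | chromium hexacarbonyl | O=C=[Cr](=C=O)(=C=O)(=C=O)(=C=O)=C=O | starting material
17 | 2-lithioallyl silyl ether (formed in the flask) | [Li]C(=C)CO[Si](C)(C)C(C)(C)C | intermediate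
18 | lithium acylchromate (formed in the flask) | [Li+].[O-]C(=[Cr](=C=O)(=C=O)(=C=O)(=C=O)=C=O)C(=C)CO[Si](C)(C)C(C)(C)C | intermediate
19 | pentacarbonyl{methoxy[3-(tert-butyldimethylsilyloxy)prop-1-en-2-yl]carbene}chromium | COC(=[Cr](=C=O)(=C=O)(=C=O)(=C=O)=C=O)C(=C)CO[Si](C)(C)C(C)(C)C | intermediate
20 | η6-Cr(CO)3 complex of phenol 21 (formed in the flask; metal fragment written after the dot) | CC1=CC[C@H]2[C@@](C)(CCC[C@@]2(C)C(=O)OCC[Si](C)(C)C)[C@@H]1Cc1cc(OC)c(CO[Si](C)(C)C(C)(C)C)cc1O.O=C=[Cr](=C=O)=C=O | intermediate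
21 | 2-(decalinylmethyl)-4-methoxy-5-(silyloxymethyl)phenol | CC1=CC[C@H]2[C@@](C)(CCC[C@@]2(C)C(=O)OCC[Si](C)(C)C)[C@@H]1Cc1cc(OC)c(CO[Si](C)(C)C(C)(C)C)cc1O | intermediate
22 | 4,4-dimethoxycyclohexa-2,5-dienone (C3' ketal, C6' ketone) | CC1=CC[C@H]2[C@@](C)(CCC[C@@]2(C)C(=O)OCC[Si](C)(C)C)[C@@H]1CC1=CC(OC)(OC)C(CO[Si](C)(C)C(C)(C)C)=CC1=O | intermediate
23 | C1',C2'-epoxy ketone ketal (oxirane as in 27) | CC1=CC[C@H]2[C@@](C)(CCC[C@@]2(C)C(=O)OCC[Si](C)(C)C)[C@@H]1C[C@]12O[C@H]1C(OC)(OC)C(CO[Si](C)(C)C(C)(C)C)=CC2=O | intermediate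
24 | C6' alcohol, OH cis to oxirane O | CC1=CC[C@H]2[C@@](C)(CCC[C@@]2(C)C(=O)OCC[Si](C)(C)C)[C@@H]1C[C@]12O[C@H]1C(OC)(OC)C(CO[Si](C)(C)C(C)(C)C)=C[C@H]2O | intermediate
25 | C3' enone with C6'–OH | CC1=CC[C@H]2[C@@](C)(CCC[C@@]2(C)C(=O)OCC[Si](C)(C)C)[C@@H]1C[C@]12O[C@H]1C(=O)C(CO[Si](C)(C)C(C)(C)C)=C[C@H]2O | intermediate
26 | C3',C6'-diol, oxirane O and both OH on one face | CC1=CC[C@H]2[C@@](C)(CCC[C@@]2(C)C(=O)OCC[Si](C)(C)C)[C@@H]1C[C@]12O[C@H]1[C@@H](O)C(CO[Si](C)(C)C(C)(C)C)=C[C@H]2O | intermediate
27 | CNP0458871.1, (1'R,2'S,3'S,6'R) carbocycle, decalin centres as in 1 | CC1=CC[C@H]2[C@@](C)(CCC[C@@]2(C)C(=O)O)[C@@H]1C[C@]12O[C@H]1[C@@H](O)C(CO)=C[C@H]2O | target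

**Totals**
Total step count: 17.
Longest linear sequence: 15 steps (steps 1–8, then 11–17).

**Steps most likely to fail**

Step 11. Alkyne insertion may be slower than thermal decay of the carbene complex. The vacant site on chromium can be occupied by the nearby C7=C8 alkene, and the C8 methyl group crowds the propargyl arm, so oligomerisation of the terminal alkyne at the metal could take over. The fallback sets out from 10 and comes back at 21; it moves the benzannulation ahead of the alkene installation.
- Keto alkyne 10, which has no alkene and a flat C8, is heated with 19 in THF and worked up in air to give the keto phenol F1.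
- TBSCl and imidazole cap the phenol as the aryl silyl ether F2.
- KN(SiMe3)2 followed by Comins' reagent gives the C7=C8 enol triflate F3.
- Me2CuLi gives the methylated aryl silyl ether F4.
- K2CO3 in MeOH removes only the aryl silyl group and delivers 21.

This order also takes the acidic alkyne C–H out of the enolate and cuprate steps.

Step 13. Facial discrimination by the ammonium ion pair may be poor, and peroxide attack at C2' may be slowed by the adjacent dimethyl ketal. The fallback sets out from 22 and comes back at 25; it reshapes the ketal and replaces ion-pair control by a metal-bound chiral peroxide.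
- Exchange with propane-1,3-diol (BF3·OEt2 cat., DME, 0 °C) gives the spiro-1,3-dioxane dienone F5, whose tied-back oxygens leave C2' more open.
- Trityl hydroperoxide with NaN(SiMe3)2 and diisopropyl tartrate (4 Å sieves, PhMe, −50 °C) gives the epoxy ketone F6.
- Luche reduction gives the C6' alcohol F7.
- p-TsOH·H2O in wet acetone removes the dioxane and gives 25.

Step 14. Hydride may be delivered from the oxirane face if the decalinylmethyl group folds over the opposite face, and conjugate reduction may compete. The fallback sets out from 23 and comes back at 24; it corrects the centre by substitution instead of relying on facial selectivity.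
- The reduction product is then the C6' epimeric alcohol F8.
- Mitsunobu inversion with 4-nitrobenzoic acid (PPh3, DIAD, THF) gives the 4-nitrobenzoate F9 with the required configuration.
- K2CO3 in MeOH releases 24.

**Further compounds**
F1 | step 11 | keto phenol (C8=O, arene as in 21) | C[C@@]12CCC[C@@]([C@H]1CCC(=O)[C@H]2Cc1cc(OC)c(CO[Si](C)(C)C(C)(C)C)cc1O)(C)C(=O)OCC[Si](C)(C)C
F2 | step 11 | keto aryl silyl ether | C[C@@]12CCC[C@@]([C@H]1CCC(=O)[C@H]2Cc1cc(OC)c(CO[Si](C)(C)C(C)(C)C)cc1O[Si](C)(C)C(C)(C)C)(C)C(=O)OCC[Si](C)(C)C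
F3 | step 11 | C7=C8 enol triflate of F2 | C[C@@]12CCC[C@@]([C@H]1CC=C(OS(=O)(=O)C(F)(F)F)[C@H]2Cc1cc(OC)c(CO[Si](C)(C)C(C)(C)C)cc1O[Si](C)(C)C(C)(C)C)(C)C(=O)OCC[Si](C)(C)C
F4 | step 11 | O-silyl ether of phenol 21 | CC1=CC[C@H]2[C@@](C)(CCC[C@@]2(C)C(=O)OCC[Si](C)(C)C)[C@@H]1Cc1cc(OC)c(CO[Si](C)(C)C(C)(C)C)cc1O[Si](C)(C)C(C)(C)C
F5 | step 13 | spiro-1,3-dioxane quinone monoketal | CC1=CC[C@H]2[C@@](C)(CCC[C@@]2(C)C(=O)OCC[Si](C)(C)C)[C@@H]1CC1=CC2(OCCCO2)C(CO[Si](C)(C)C(C)(C)C)=CC1=O
F6 | step 13 | epoxy ketone dioxane ketal | CC1=CC[C@H]2[C@@](C)(CCC[C@@]2(C)C(=O)OCC[Si](C)(C)C)[C@@H]1C[C@]12O[C@H]1C3(OCCCO3)C(CO[Si](C)(C)C(C)(C)C)=CC2=O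
F7 | step 13 | C6' alcohol dioxane ketal | CC1=CC[C@H]2[C@@](C)(CCC[C@@]2(C)C(=O)OCC[Si](C)(C)C)[C@@H]1C[C@]12O[C@H]1C3(OCCCO3)C(CO[Si](C)(C)C(C)(C)C)=C[C@H]2O
F8 | step 14 | C6' epimer of 24 | CC1=CC[C@H]2[C@@](C)(CCC[C@@]2(C)C(=O)OCC[Si](C)(C)C)[C@@H]1C[C@]12O[C@H]1C(OC)(OC)C(CO[Si](C)(C)C(C)(C)C)=C[C@@H]2O
F9 | step 14 | C6' 4-nitrobenzoate with the configuration of 24 | CC1=CC[C@H]2[C@@](C)(CCC[C@@]2(C)C(=O)OCC[Si](C)(C)C)[C@@H]1C[C@]12O[C@H]1C(OC)(OC)C(CO[Si](C)(C)C(C)(C)C)=C[C@H]2OC(=O)c3ccc(cc3)[N+](=O)[O-]
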